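The route rests on closing the cyclohexane at its least hindered ring bond, C4–C5 (C1 = carbinol carbon, C2 = gem-dimethyl carbon, C6 = methylidene carbon). C5, C6 and the exocyclic CH2 are a 2-substituted allyl unit whose two termini are interchangeable, so an acyclic allylic phosphate with the C1 stereocentre already set by lactate-based chelation control is cyclised by one-pot hydroboration of its 1,1-dimethylallyl vinyl group and copper-catalysed allyl–alkyl coupling, which delivers ring and exocyclic alkene together. The chain is then extended and the 1,2-dioxane closed last by 6-endo iodoperoxidation of a Z-alkene by a secondary hydroperoxide made with inversion.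

Key step: step 9

Remark: the cyclohexane locants above are used throughout; 2-methoxypropan-2-yl hydroperoxide (step 16) is assumed to be prepared beforehand by ozonolysis of 2,3-dimethylbut-2-ene in methanol.

Step 1
Reactants: 1 ethyl (2S)-2-hydroxypropanoate (ethyl (S)-lactate)
Product: 2 (2S)-2-hydroxy-N-methoxy-N-methylpropanamide
Conditions: MeNH(OMe)·HCl, i-PrMgCl, THF, −20 to 0 °C
Reagents that add atoms: N,O-dimethylhydroxylamine hydrochloride CNOC.Cl
Why: Aminolysis of the ester by the magnesium amide of N,O-dimethylhydroxylamine (Weinreb amide formation) should leave the α-stereocentre untouched, because it is held as its magnesium alkoxide.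

Step 2
Reactants: 2 lactate Weinreb amide; 3 (4-bromobut-1-yn-1-yl)trimethylsilane
Product: 5 (2S)-2-hydroxy-7-(trimethylsilyl)hept-6-yn-3-one, via Grignard reagent 4 (not isolated)
Conditions: 3, Mg, THF; 2 pre-treated with i-PrMgCl (1 equiv), then 4, THF, 0 °C; aq. NH4Cl
Reagents that add atoms: none
Why: Grignard addition to the Weinreb amide stops at the chelated tetrahedral magnesium intermediate, so work-up should release ketone 5 without over-addition and with the lactate stereocentre intact.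

Step 3
Reactants: 5 α-hydroxy ketone
Product: 6 (2S,3S)-3-(2-methylbut-3-en-2-yl)-7-(trimethylsilyl)hept-6-yne-2,3-diol
Conditions: prenyl bromide, In powder, THF/H2O, rt
Reagents that add atoms: prenyl bromide (1-bromo-3-methylbut-2-ene) CC(C)=CCBr
Why: In this Barbier-type indium-mediated allylation the prenyl reagent reacts at its γ-carbon to give the 1,1-dimethylallyl group, and a five-membered chelate of the ketone oxygen and the free α-hydroxyl directs attack anti to the α-methyl group (Cram chelate model), which should set the tertiary carbinol as (3S).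

Step 4
Reactants: 6 diol
Product: 7 (3S)-3-hydroxy-3-(2-methylbut-3-en-2-yl)-7-(trimethylsilyl)hept-6-yn-2-one
Conditions: SO3·pyridine, DMSO, i-Pr2NEt, CH2Cl2, 0 °C
Reagents that add atoms: none
Why: Parikh–Doering oxidation can only oxidise the secondary alcohol, which erases the auxiliary stereocentre after it has done its work and leaves the tertiary carbinol untouched.

Step 5
Reactants: 7 tertiary α-hydroxy ketone
Product: 8 (3S)-3-(2-methylbut-3-en-2-yl)-3-[(triethylsilyl)oxy]-7-(trimethylsilyl)hept-6-yn-2-one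
Conditions: TESOTf, 2,6-lutidine, CH2Cl2, −78 to 0 °C
Reagents that add atoms: triethylsilyl trifluoromethanesulfonate CC[Si](CC)(CC)OS(=O)(=O)C(F)(F)F
Why: Silylation of the hindered tertiary alcohol with the silyl triflate (2,6-lutidine is too weak a base to enolise the ketone in the cold) masks a hydroxyl that would otherwise fragment by retro-allylation as its alkoxide or add to electrophiles later.

Step 6
Reactants: 8 α-silyloxy methyl ketone
Product: 9 (3R)-2,4,4-trimethyl-3-[(triethylsilyl)oxy]-3-[4-(trimethylsilyl)but-3-yn-1-yl]hexa-1,5-diene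
Conditions: Ph3PCH3Br, KHMDS, THF, 0 °C to reflux
Reagents that add atoms: methyltriphenylphosphonium bromide C[P+](c1ccccc1)(c1ccccc1)c1ccccc1.[Br-]
Why: Wittig methylenation of the hindered methyl ketone gives the isopropenyl group that holds the future C5, C6 and exocyclic carbon (the descriptor changes only because the priorities change).

Step 7
Reactants: 9 isopropenyl silyl ether
Product: 10 (3S)-4,4-dimethyl-2-methylidene-3-[(triethylsilyl)oxy]-3-[4-(trimethylsilyl)but-3-yn-1-yl]hex-5-en-1-ol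
Conditions: SeO2 (0.5 equiv), t-BuOOH, CH2Cl2, rt
Reagents that add atoms: selenium dioxide O=[Se]=O; tert-butyl hydroperoxide CC(C)(C)OO
Why: Riley allylic oxidation (ene reaction with SeO2, then [2,3]-sigmatropic shift) should functionalise the isopropenyl methyl group, the only allylic C–H position in the molecule, without cationic intermediates that could trigger a semipinacol shift, while the propargylic CH2 is protected because the ene step would have to bond selenium to the silyl-bearing alkyne carbon.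

Step 8
Reactants: 10 allylic alcohol
Product: 11 diethyl (3S)-4,4-dimethyl-2-methylidene-3-[(triethylsilyl)oxy]-3-[4-(trimethylsilyl)but-3-yn-1-yl]hex-5-en-1-yl phosphate
Conditions: ClP(O)(OEt)2, pyridine, DMAP (cat.), CH2Cl2, 0 °C
Reagents that add atoms: diethyl chlorophosphate CCOP(=O)(Cl)OCC
Why: O-Phosphorylation of the primary allylic alcohol installs the leaving group needed for copper-mediated allylic substitution.

Step 9
Reactants: 11 allylic phosphate
Product: 13 triethyl{[(1S)-2,2-dimethyl-6-methylidene-1-[4-(trimethylsilyl)but-3-yn-1-yl]cyclohexyl]oxy}silane, via B-alkyl-9-BBN 12 (not isolated)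
Conditions: 9-BBN dimer (0.55 equiv), THF, 0 °C to rt; then CuOAc (10 mol %), KOtBu (1.1 equiv), THF (0.02 M), 60 °C
Reagents that add atoms: none
Why: 9-BBN adds anti-Markovnikov to the monosubstituted vinyl group and places boron on the future C4; KOtBu turns the B-alkyl-9-BBN 12 into a borate that passes the primary alkyl group to copper, and the alkylcopper substitutes the allylic phosphate with loss of diethyl phosphate. The closest known reaction type is the copper-catalysed allyl–alkyl coupling of B-alkyl-9-BBN reagents with allylic phosphates, run here within one molecule. The cyclohexane closes by C4–C5 bond formation either as 6-exo-tet attack at the CH2OP carbon or as 6-endo addition to the =CH2 terminus followed by β-elimination (formal SN2′); because both allyl termini are CH2 groups on the same carbon, the two modes give the same 6-methylidenecyclohexane. No stereocentre is formed, and C1 is carried unchanged because its silyl ether is not a leaving group under these basic conditions. The step needs chemoselective hydroboration, which the steric and electronic deactivation of the 1,1-disubstituted allylic phosphate alkene (quaternary neighbour, allylic oxygen) and of the silylalkyne should secure, and ring closure over oligomerisation, which high dilution and the gem-dimethyl group in the tether should secure.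

Step 10
Reactants: 13 methylidenecyclohexane with silylalkyne side chain
Product: 15 6-[(1S)-2,2-dimethyl-6-methylidene-1-[(triethylsilyl)oxy]cyclohexyl]hex-3-yn-1-ol, via lithium acetylide 14 (not isolated)
Conditions: MeLi·LiBr, THF, 0 °C to rt; then BF3·OEt2, oxirane, −78 °C
Reagents that add atoms: oxirane C1CO1
Why: Methyllithium cleaves the alkynyl C–Si bond to give acetylide 14, which opens BF3-activated oxirane (SN2 alkynylation of an epoxide) to the homopropargylic alcohol.

Step 11
Reactants: 15 homopropargylic alcohol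
Product: 16 (3Z)-6-[(1S)-2,2-dimethyl-6-methylidene-1-[(triethylsilyl)oxy]cyclohexyl]-4-methylhex-3-en-1-ol
Conditions: MeMgBr (4 equiv), Fe(acac)3 (15 mol %), THF, 0 °C to rt; aq. NH4Cl
Reagents that add atoms: methylmagnesium bromide C[Mg]Br
Why: Alkoxide-directed iron-catalysed syn-carbomagnesiation of the homopropargylic alcohol delivers methyl to the alkyne carbon remote from oxygen, and protonation of the vinylmagnesium species should give the trisubstituted alkene with the Z geometry that the later anti addition requires.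

Step 12
Reactants: 16 (Z)-homoallylic alcohol
Product: 17 (3Z)-6-[(1S)-2,2-dimethyl-6-methylidene-1-[(triethylsilyl)oxy]cyclohexyl]-4-methylhex-3-enal
Conditions: Dess–Martin periodinane, NaHCO3, CH2Cl2, 0 °C; used crude
Reagents that add atoms: none
Why: Dess–Martin oxidation under buffered, cold conditions should give the β,γ-unsaturated aldehyde, which is used at once so that the double bond does not move into conjugation.

Step 13
Reactants: 17 β,γ-unsaturated aldehyde; 18 (4S)-4-benzyl-3-propanoyl-1,3-oxazolidin-2-one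
Product: 20 (4S)-4-benzyl-3-[(2S,3R,5Z)-8-[(1S)-2,2-dimethyl-6-methylidene-1-[(triethylsilyl)oxy]cyclohexyl]-3-hydroxy-2,6-dimethyloct-5-enoyl]-1,3-oxazolidin-2-one, via boron enolate 19 (not isolated)
Conditions: 18, Bu2BOTf, Et3N, CH2Cl2, −78 to 0 °C; then 17, −78 to 0 °C; pH 7 buffer, MeOH, 30% H2O2
Reagents that add atoms: none
Why: In this Evans syn-aldol reaction the Z-boron enolate 19 reacts through a Zimmerman–Traxler chair on the face away from the benzyl group of the auxiliary, which should set (2S,3R): C2 becomes the α-carbon of the propanoate and the C3 oxygen is later replaced with inversion.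

Step 14
Reactants: 20 aldol adduct
Product: 21 (2R,3R,5Z)-8-[(1S)-2,2-dimethyl-6-methylidene-1-[(triethylsilyl)oxy]cyclohexyl]-2,6-dimethyloct-5-ene-1,3-diol
Conditions: LiBH4, MeOH (1 equiv), THF, 0 °C
Reagents that add atoms: none
Why: Reductive cleavage of the imide with LiBH4 releases the auxiliary and brings C1 to the alcohol level, so that the C3 oxygen can later be activated without β-elimination toward a carbonyl group (descriptors change by priority only).

Step 15
Reactants: 21 1,3-diol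
Product: 22 (2R,3R,5Z)-1-[(tert-butyldimethylsilyl)oxy]-8-[(1S)-2,2-dimethyl-6-methylidene-1-[(triethylsilyl)oxy]cyclohexyl]-2,6-dimethyloct-5-en-3-ol
Conditions: TBSCl, imidazole, CH2Cl2, 0 °C
Reagents that add atoms: tert-butyldimethylsilyl chloride CC(C)(C)[Si](C)(C)Cl
Why: Silylation with TBSCl discriminates the unhindered primary hydroxyl from the secondary one, so only the C3 hydroxyl stays free.

Step 16
Reactants: 22 secondary alcohol
Product: 24 tert-butyl{[(2R,3S,5Z)-8-[(1S)-2,2-dimethyl-6-methylidene-1-[(triethylsilyl)oxy]cyclohexyl]-3-[(2-methoxypropan-2-yl)peroxy]-2,6-dimethyloct-5-en-1-yl]oxy}dimethylsilane, via triflate 23 (not isolated)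
Conditions: Tf2O, 2,6-lutidine, CH2Cl2, −78 °C; then MeOC(CH3)2OOH, KOtBu, THF, −78 to −20 °C
Reagents that add atoms: 2-methoxypropan-2-yl hydroperoxide COC(C)(C)OO
Why: SN2 displacement of the secondary triflate by the potassium salt of the peroxyketal hydroperoxide (O-alkylation of a peroxide anion) should invert C3, turning the (3R) alcohol into the (3S) peroxide that becomes the CH peroxy carbon of the dioxane.

Step 17
Reactants: 24 peroxyketal
Product: 26 (3S,4S,6S)-6-[(2R)-1-[(tert-butyldimethylsilyl)oxy]propan-2-yl]-3-{2-[(1S)-2,2-dimethyl-6-methylidene-1-[(triethylsilyl)oxy]cyclohexyl]ethyl}-4-iodo-3-methyl-1,2-dioxane, via hydroperoxide 25 (not isolated)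
Conditions: PPTS, MeOH, 0 °C; then N-iodosuccinimide, CH2Cl2, 0 °C, dark
Reagents that add atoms: N-iodosuccinimide O=C1CCC(=O)N1I
Why: Methanolysis unmasks hydroperoxide 25, and 6-endo iodoperoxidation (halocyclisation) joins the peroxide oxygen to the more substituted alkene carbon (Markovnikov) by anti addition across the Z-alkene through a chair with the silyloxypropyl side chain equatorial, which should place the ethyl-linked chain on the new quaternary carbon axial and cis to that side chain, as the target requires.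

Step 18
Reactants: 26 iodo-1,2-dioxane
Product: 27 (3R,6S)-6-[(2R)-1-[(tert-butyldimethylsilyl)oxy]propan-2-yl]-3-{2-[(1S)-2,2-dimethyl-6-methylidene-1-[(triethylsilyl)oxy]cyclohexyl]ethyl}-3-methyl-1,2-dioxane
Conditions: Bu3SnH (5 equiv), Et3B (0.2 equiv), air, toluene (1 M), 0 °C
Reagents that add atoms: none
Why: Radical-chain hydrodeiodination with concentrated Bu3SnH removes the iodine, and the ring radical cannot reach the collinear geometry needed to attack the O–O bond, so the dioxane should survive.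

Step 19
Reactants: 27 bis-silylated dioxane
Product: 28 (2R)-2-[(3S,6R)-6-{2-[(1S)-1-hydroxy-2,2-dimethyl-6-methylidenecyclohexyl]ethyl}-6-methyl-1,2-dioxan-3-yl]propan-1-ol
Conditions: HF·pyridine, pyridine, THF, 0 °C to rt
Reagents that add atoms: none
Why: Fluoride-mediated desilylation cleaves the primary TBS ether and the tertiary TES ether under buffered conditions that should spare the peroxide and the tertiary allylic alcohol.

Step 20
Reactants: 28 diol
Product: 30 methyl (2S)-2-[(3S,6R)-6-{2-[(1S)-1-hydroxy-2,2-dimethyl-6-methylidenecyclohexyl]ethyl}-6-methyl-1,2-dioxan-3-yl]propanoate, via carboxylic acid 29 (not isolated)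
Conditions: TEMPO (0.2 equiv), PhI(OAc)2, MeCN/H2O, rt; then TMSCHN2, toluene/MeOH, 0 °C
Reagents that add atoms: water O; trimethylsilyldiazomethane C[Si](C)(C)C=[N+]=[N-]
Why: Oxoammonium (TEMPO) oxidation converts only the primary alcohol into the acid through the aldehyde hydrate, and base-free methylation with TMSCHN2 avoids epimerisation at C2 and β-elimination of the peroxide.

Compound list
1 | ethyl (2S)-2-hydroxypropanoate | C[C@H](O)C(=O)OCC | starting material
2 | (2S)-2-hydroxy-N-methoxy-N-methylpropanamide | C[C@H](O)C(=O)N(C)OC | intermediate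
3 | (4-bromobut-1-yn-1-yl)trimethylsilane | C[Si](C)(C)C#CCCBr | starting material
4 | [4-(trimethylsilyl)but-3-yn-1-yl]magnesium bromide | C[Si](C)(C)C#CCC[Mg]Br | intermediate
5 | (2S)-2-hydroxy-7-(trimethylsilyl)hept-6-yn-3-one | C[C@H](O)C(=O)CCC#C[Si](C)(C)C | intermediate
6 | (2S,3S)-3-(2-methylbut-3-en-2-yl)-7-(trimethylsilyl)hept-6-yne-2,3-diol | C[C@H](O)[C@](O)(CCC#C[Si](C)(C)C)C(C)(C)C=C | intermediate
7 | (3S)-3-hydroxy-3-(2-methylbut-3-en-2-yl)-7-(trimethylsilyl)hept-6-yn-2-one | CC(=O)[C@](O)(CCC#C[Si](C)(C)C)C(C)(C)C=C | intermediate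
8 | (3S)-3-(2-methylbut-3-en-2-yl)-3-[(triethylsilyl)oxy]-7-(trimethylsilyl)hept-6-yn-2-one | CC(=O)[C@](O[Si](CC)(CC)CC)(CCC#C[Si](C)(C)C)C(C)(C)C=C | intermediate
9 | (3R)-2,4,4-trimethyl-3-[(triethylsilyl)oxy]-3-[4-(trimethylsilyl)but-3-yn-1-yl]hexa-1,5-diene | CC(=C)[C@](O[Si](CC)(CC)CC)(CCC#C[Si](C)(C)C)C(C)(C)C=C | intermediate
10 | (3S)-4,4-dimethyl-2-methylidene-3-[(triethylsilyl)oxy]-3-[4-(trimethylsilyl)but-3-yn-1-yl]hex-5-en-1-ol | OCC(=C)[C@](O[Si](CC)(CC)CC)(CCC#C[Si](C)(C)C)C(C)(C)C=C | intermediate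
11 | diethyl (3S)-4,4-dimethyl-2-methylidene-3-[(triethylsilyl)oxy]-3-[4-(trimethylsilyl)but-3-yn-1-yl]hex-5-en-1-yl phosphate | CCOP(=O)(OCC)OCC(=C)[C@](O[Si](CC)(CC)CC)(CCC#C[Si](C)(C)C)C(C)(C)C=C | intermediate
12 | diethyl (3S)-6-(9-borabicyclo[3.3.1]nonan-9-yl)-4,4-dimethyl-2-methylidene-3-[(triethylsilyl)oxy]-3-[4-(trimethylsilyl)but-3-yn-1-yl]hexyl phosphate | CCOP(=O)(OCC)OCC(=C)[C@](O[Si](CC)(CC)CC)(CCC#C[Si](C)(C)C)C(C)(C)CCB1C2CCCC1CCC2 | intermediate
13 | triethyl{[(1S)-2,2-dimethyl-6-methylidene-1-[4-(trimethylsilyl)but-3-yn-1-yl]cyclohexyl]oxy}silane | C=C1CCCC(C)(C)[C@@]1(O[Si](CC)(CC)CC)CCC#C[Si](C)(C)C | intermediate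
14 | {4-[(1S)-2,2-dimethyl-6-methylidene-1-[(triethylsilyl)oxy]cyclohexyl]but-1-yn-1-yl}lithium | C=C1CCCC(C)(C)[C@@]1(O[Si](CC)(CC)CC)CCC#C[Li] | intermediate
15 | 6-[(1S)-2,2-dimethyl-6-methylidene-1-[(triethylsilyl)oxy]cyclohexyl]hex-3-yn-1-ol | C=C1CCCC(C)(C)[C@@]1(O[Si](CC)(CC)CC)CCC#CCCO | intermediate
16 | (3Z)-6-[(1S)-2,2-dimethyl-6-methylidene-1-[(triethylsilyl)oxy]cyclohexyl]-4-methylhex-3-en-1-ol | C=C1CCCC(C)(C)[C@@]1(O[Si](CC)(CC)CC)CC/C(C)=C\CCO | intermediate
17 | (3Z)-6-[(1S)-2,2-dimethyl-6-methylidene-1-[(triethylsilyl)oxy]cyclohexyl]-4-methylhex-3-enal | C=C1CCCC(C)(C)[C@@]1(O[Si](CC)(CC)CC)CC/C(C)=C\CC=O | intermediate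
18 | (4S)-4-benzyl-3-propanoyl-1,3-oxazolidin-2-one | CCC(=O)N1[C@@H](Cc2ccccc2)COC1=O | starting material
19 | (Z)-dibutylboron enolate of 18 | C/C=C(\OB(CCCC)CCCC)N1[C@@H](Cc2ccccc2)COC1=O | intermediate
20 | (4S)-4-benzyl-3-[(2S,3R,5Z)-8-[(1S)-2,2-dimethyl-6-methylidene-1-[(triethylsilyl)oxy]cyclohexyl]-3-hydroxy-2,6-dimethyloct-5-enoyl]-1,3-oxazolidin-2-one | C=C1CCCC(C)(C)[C@@]1(O[Si](CC)(CC)CC)CC/C(C)=C\C[C@@H](O)[C@H](C)C(=O)N1[C@@H](Cc2ccccc2)COC1=O | intermediate
21 | (2R,3R,5Z)-8-[(1S)-2,2-dimethyl-6-methylidene-1-[(triethylsilyl)oxy]cyclohexyl]-2,6-dimethyloct-5-ene-1,3-diol | C=C1CCCC(C)(C)[C@@]1(O[Si](CC)(CC)CC)CC/C(C)=C\C[C@@H](O)[C@H](C)CO | intermediate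
22 | (2R,3R,5Z)-1-[(tert-butyldimethylsilyl)oxy]-8-[(1S)-2,2-dimethyl-6-methylidene-1-[(triethylsilyl)oxy]cyclohexyl]-2,6-dimethyloct-5-en-3-ol | C=C1CCCC(C)(C)[C@@]1(O[Si](CC)(CC)CC)CC/C(C)=C\C[C@@H](O)[C@H](C)CO[Si](C)(C)C(C)(C)C | intermediate
23 | (2R,3R,5Z)-1-[(tert-butyldimethylsilyl)oxy]-8-[(1S)-2,2-dimethyl-6-methylidene-1-[(triethylsilyl)oxy]cyclohexyl]-2,6-dimethyloct-5-en-3-yl trifluoromethanesulfonate | C=C1CCCC(C)(C)[C@@]1(O[Si](CC)(CC)CC)CC/C(C)=C\C[C@@H](OS(=O)(=O)C(F)(F)F)[C@H](C)CO[Si](C)(C)C(C)(C)C | intermediate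
24 | tert-butyl{[(2R,3S,5Z)-8-[(1S)-2,2-dimethyl-6-methylidene-1-[(triethylsilyl)oxy]cyclohexyl]-3-[(2-methoxypropan-2-yl)peroxy]-2,6-dimethyloct-5-en-1-yl]oxy}dimethylsilane | C=C1CCCC(C)(C)[C@@]1(O[Si](CC)(CC)CC)CC/C(C)=C\C[C@H](OOC(C)(C)OC)[C@H](C)CO[Si](C)(C)C(C)(C)C | intermediate
25 | tert-butyl{[(2R,3S,5Z)-8-[(1S)-2,2-dimethyl-6-methylidene-1-[(triethylsilyl)oxy]cyclohexyl]-3-hydroperoxy-2,6-dimethyloct-5-en-1-yl]oxy}dimethylsilane | C=C1CCCC(C)(C)[C@@]1(O[Si](CC)(CC)CC)CC/C(C)=C\C[C@H](OO)[C@H](C)CO[Si](C)(C)C(C)(C)C | intermediate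
26 | (3S,4S,6S)-6-[(2R)-1-[(tert-butyldimethylsilyl)oxy]propan-2-yl]-3-{2-[(1S)-2,2-dimethyl-6-methylidene-1-[(triethylsilyl)oxy]cyclohexyl]ethyl}-4-iodo-3-methyl-1,2-dioxane | C=C1CCCC(C)(C)[C@@]1(O[Si](CC)(CC)CC)CC[C@@]1(C)[C@@H](I)C[C@@H]([C@H](C)CO[Si](C)(C)C(C)(C)C)OO1 | intermediate
27 | (3R,6S)-6-[(2R)-1-[(tert-butyldimethylsilyl)oxy]propan-2-yl]-3-{2-[(1S)-2,2-dimethyl-6-methylidene-1-[(triethylsilyl)oxy]cyclohexyl]ethyl}-3-methyl-1,2-dioxane | C=C1CCCC(C)(C)[C@@]1(O[Si](CC)(CC)CC)CC[C@@]1(C)CC[C@@H]([C@H](C)CO[Si](C)(C)C(C)(C)C)OO1 | intermediate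
28 | (2R)-2-[(3S,6R)-6-{2-[(1S)-1-hydroxy-2,2-dimethyl-6-methylidenecyclohexyl]ethyl}-6-methyl-1,2-dioxan-3-yl]propan-1-ol | C=C1CCCC(C)(C)[C@@]1(O)CC[C@@]1(C)CC[C@@H]([C@H](C)CO)OO1 | intermediate
29 | (2S)-2-[(3S,6R)-6-{2-[(1S)-1-hydroxy-2,2-dimethyl-6-methylidenecyclohexyl]ethyl}-6-methyl-1,2-dioxan-3-yl]propanoic acid | C=C1CCCC(C)(C)[C@@]1(O)CC[C@@]1(C)CC[C@@H]([C@H](C)C(=O)O)OO1 | intermediate
30 | methyl (2S)-2-[(3S,6R)-6-{2-[(1S)-1-hydroxy-2,2-dimethyl-6-methylidenecyclohexyl]ethyl}-6-methyl-1,2-dioxan-3-yl]propanoate | C=C1CCCC(C)(C)[C@@]1(O)CC[C@@]1(C)CC[C@@H]([C@H](C)C(=O)OC)OO1 | target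

Total step count: 20. Longest linear sequence: 20 steps (1 to 30).

Steps most likely to fail

1. Step 9 (ring closure). 9-BBN may fail to discriminate the vinyl group from the allylic phosphate alkene, or the alkylcopper may couple between molecules or be protonated before it closes the ring. The fallback sets out from 8 and forms the same C4–C5 bond by enolate alkylation. Hydroboration of the vinyl group with 9-BBN and oxidation with NaBO3 would give the primary alcohol (3S)-3-(4-hydroxy-2-methylbutan-2-yl)-3-[(triethylsilyl)oxy]-7-(trimethylsilyl)hept-6-yn-2-one F1. I2, PPh3 and imidazole would convert it into the iodide (3S)-3-(4-iodo-2-methylbutan-2-yl)-3-[(triethylsilyl)oxy]-7-(trimethylsilyl)hept-6-yn-2-one F2. KHMDS in THF at −78 °C would form the only possible enolate (on the methyl group), which closes the ring by 6-exo-tet C-alkylation to the cyclohexanone (2S)-3,3-dimethyl-2-[(triethylsilyl)oxy]-2-[4-(trimethylsilyl)but-3-yn-1-yl]cyclohexan-1-one F3. Wittig methylenation of F3 (Ph3PCH3Br, KHMDS) comes back to the route at 13.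

2. Step 16 (peroxide by SN2). At the β-branched secondary carbon, elimination or ionisation of the triflate assisted by the homoallylic double bond may outrun displacement. The fallback sets out from 22, makes the tertiary C–O bond first and closes the ring by an intramolecular displacement. MsCl and Et3N would give the mesylate (2R,3R,5Z)-1-[(tert-butyldimethylsilyl)oxy]-8-[(1S)-2,2-dimethyl-6-methylidene-1-[(triethylsilyl)oxy]cyclohexyl]-2,6-dimethyloct-5-en-3-yl methanesulfonate F4. Reagent-controlled Shi epoxidation (carbohydrate-derived ketone of the required handedness, KHSO5) of the trisubstituted alkene would give the cis-5,6-epoxide of F4 F5. Ethereal H2O2 with catalytic phosphomolybdic acid (H3PMo12O40) would open the epoxide at its tertiary carbon with inversion to the 6-hydroperoxy-5-hydroxy derivative of F4 F6. KOtBu and 18-crown-6 would close the ring by 6-exo-tet displacement of the mesylate with inversion to (3S,4S,6S)-6-[(2R)-1-[(tert-butyldimethylsilyl)oxy]propan-2-yl]-3-{2-[(1S)-2,2-dimethyl-6-methylidene-1-[(triethylsilyl)oxy]cyclohexyl]ethyl}-3-methyl-1,2-dioxan-4-ol F7. Phenyl chlorothionoformate and pyridine would give the O-phenyl thiocarbonate of F7 F8, and Barton–McCombie reduction (Bu3SnH, Et3B) comes back to the route at 27.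

3. Step 3 (tertiary carbinol). Addition through a non-chelated transition state would erode facial selectivity, and the hindered prenyl reagent may add sluggishly to the ketone. The fallback sets out from 2, reverses the order of the two C–C bond formations and relies on Felkin–Anh control. Prenylmagnesium chloride (γ-attack on the Weinreb amide) would give (2S)-2-hydroxy-4,4-dimethylhex-5-en-3-one F9. TBSOTf and 2,6-lutidine would give its non-chelating silyl ether (2S)-2-[(tert-butyldimethylsilyl)oxy]-4,4-dimethylhex-5-en-3-one F10. Addition of Grignard reagent 4 anti to the silyloxy group (Felkin–Anh) would give (2S,3S)-2-[(tert-butyldimethylsilyl)oxy]-3-(2-methylbut-3-en-2-yl)-7-(trimethylsilyl)hept-6-yn-3-ol F11, and HF·pyridine comes back to the route at 6.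

Further compounds
F1 | step 9 | (3S)-3-(4-hydroxy-2-methylbutan-2-yl)-3-[(triethylsilyl)oxy]-7-(trimethylsilyl)hept-6-yn-2-one | CC(=O)[C@](O[Si](CC)(CC)CC)(CCC#C[Si](C)(C)C)C(C)(C)CCO
F2 | step 9 | (3S)-3-(4-iodo-2-methylbutan-2-yl)-3-[(triethylsilyl)oxy]-7-(trimethylsilyl)hept-6-yn-2-one | CC(=O)[C@](O[Si](CC)(CC)CC)(CCC#C[Si](C)(C)C)C(C)(C)CCI
F3 | step 9 | (2S)-3,3-dimethyl-2-[(triethylsilyl)oxy]-2-[4-(trimethylsilyl)but-3-yn-1-yl]cyclohexan-1-one | O=C1CCCC(C)(C)[C@@]1(O[Si](CC)(CC)CC)CCC#C[Si](C)(C)C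
F4 | step 16 | (2R,3R,5Z)-1-[(tert-butyldimethylsilyl)oxy]-8-[(1S)-2,2-dimethyl-6-methylidene-1-[(triethylsilyl)oxy]cyclohexyl]-2,6-dimethyloct-5-en-3-yl methanesulfonate | C=C1CCCC(C)(C)[C@@]1(O[Si](CC)(CC)CC)CC/C(C)=C\C[C@@H](OS(C)(=O)=O)[C@H](C)CO[Si](C)(C)C(C)(C)C
F5 | step 16 | cis-5,6-epoxide of F4 (oxirane from the Z-alkene, stereochemistry as in the SMILES) | C=C1CCCC(C)(C)[C@@]1(O[Si](CC)(CC)CC)CC[C@@]2(C)O[C@H]2C[C@@H](OS(C)(=O)=O)[C@H](C)CO[Si](C)(C)C(C)(C)C
F6 | step 16 | 6-hydroperoxy-5-hydroxy derivative of F4 (tertiary hydroperoxide, secondary alcohol, mesylate retained, stereochemistry as in the SMILES) | C=C1CCCC(C)(C)[C@@]1(O[Si](CC)(CC)CC)CC[C@@](OO)(C)[C@@H](O)C[C@@H](OS(C)(=O)=O)[C@H](C)CO[Si](C)(C)C(C)(C)C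
F7 | step 16 | (3S,4S,6S)-6-[(2R)-1-[(tert-butyldimethylsilyl)oxy]propan-2-yl]-3-{2-[(1S)-2,2-dimethyl-6-methylidene-1-[(triethylsilyl)oxy]cyclohexyl]ethyl}-3-methyl-1,2-dioxan-4-ol | C=C1CCCC(C)(C)[C@@]1(O[Si](CC)(CC)CC)CC[C@@]1(C)[C@@H](O)C[C@@H]([C@H](C)CO[Si](C)(C)C(C)(C)C)OO1
F8 | step 16 | O-phenyl thiocarbonate of F7 | C=C1CCCC(C)(C)[C@@]1(O[Si](CC)(CC)CC)CC[C@@]1(C)[C@@H](OC(=S)Oc2ccccc2)C[C@@H]([C@H](C)CO[Si](C)(C)C(C)(C)C)OO1
F9 | step 3 | (2S)-2-hydroxy-4,4-dimethylhex-5-en-3-one | C[C@H](O)C(=O)C(C)(C)C=C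
F10 | step 3 | (2S)-2-[(tert-butyldimethylsilyl)oxy]-4,4-dimethylhex-5-en-3-one | C[C@H](O[Si](C)(C)C(C)(C)C)C(=O)C(C)(C)C=C
F11 | step 3 | (2S,3S)-2-[(tert-butyldimethylsilyl)oxy]-3-(2-methylbut-3-en-2-yl)-7-(trimethylsilyl)hept-6-yn-3-ol | C[C@H](O[Si](C)(C)C(C)(C)C)[C@](O)(CCC#C[Si](C)(C)C)C(C)(C)C=C
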